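At 6.0 h, the time of reading, the question about the red flask is where X stops, and whether anything done then can move it.

| flask | E | J | remark | time |
|---|---|---|---|---|
| red | 0.24 M | 0.50 equiv | the very flask that is asked about, followed so far |  |
| violet | 0.12 M | 0.50 equiv | run made earlier |  |
| flask | 0.24 M | 0.500 equiv |  | 6.0 h |

| red: time / min | red: X / % | violet: time / min | violet: X / % |
|---|---|---|---|
| 80.0 | 48.7 | 1.33 | 0.5 |
| 150 | 50.3 | 4.00 | 3.0 |
| 240 | 50.0 | 8.00 | 12.0 |
| 300 | 51.0 | 12.0 | 15.7 |
| 360 | 51.1 | 15.0 | 18.2 |

(scatter of a reading: 1 percentage point)

- X that was removed still counts
- additions bring no volume worth counting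

- delta: at 6.0 h add E, 50.0 % of the amount charged, then wait 12 h
- zeta: at 6.0 h add J, 100 % of the amount charged, then wait 12 h
- beta: at 6.0 h take out 90 % of the X then present, then wait 12 h
- theta: change nothing and wait 12 h more

- X, in percent of the E first charged, at 6.0 h
- the remedy with the largest gain of X, or "none" below 2 percentage points (delta / zeta / beta / theta / none)
- X present, with what was taken out counted in, in percent of the E first charged, after delta
- X present, with what was taken out counted in, in percent of the E first charged, after zeta

Read down the red table: X stands at 48.7 % at 80.0 min and at 50.3 % at 150 min, and it ends at 51.1 % at 360 min. The last four readings average 50.6 %, and from the first of them to the last X climbs 0.8 percentage points, less than the scatter of 1 point in one reading. So the red run has stopped within its scatter. The violet table tells something else: at 15.0 min X is 18.2 % and still rising, so that run shows speed, not a stopping point.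

Suppose each X costs one E and one J. Then J is the limiting reagent, and X in the red flask stops at the ceiling: J charged per E first charged, taken as no more than the whole of the E, 50.0 %. This number comes from the charges and the plateau from the readings, so their agreement is a check: they differ by 0.6 points, inside the scatter of one reading.

My own reckoning therefore puts X at 50.0 % at 6.0 h. Zeta lifts the ceiling to 100 %, while delta, beta and theta add no J and leave it at 50.0 %. The ceiling does not tell how near X comes to it in 12 h.

The forecast gives 50.3 % now, above my figure, names zeta as the remedy, and gives 50.5 % after delta and 97 % after zeta. Its ground: “the simplest reading is 1:1 consumption with J exhausted, not equilibrium or catalyst death”.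

The red flask gives 50.0 % at 6.0 h, equal to the ceiling of 50.0 %, with 0 % of the J charged and 50.0 % of the E charged still free at 360 min.

Z → X (k = 0.330 min⁻¹); E + J ⇌ Z (K = 4.30 L mol⁻¹, k = 0.450 L mol⁻¹ min⁻¹) Zeta is the remedy, gaining 48 points and reaching 98.3 %, which is 1.7 points under its ceiling of 100 %, while delta stays at 50.0 %. The same flask charged with 0.120 equiv of J has its ceiling at 12.0 %, and at 360 min it gives 12.0 %.

(The data were generated by integration from invented constants; the scatter is artificial.)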